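**Retrosynthetic overview**

1. Last bond: C2–OH of the unprimed half, by α-hydroxylation of the C3 ketone of spiro adduct 10 (caesium dienolate, O2).
2. Cyclohexene C2–C1=C10–C14–C15'–C4' with the spiro centre C4': Diels–Alder reaction of dienone 9 (diene C14=C10–C1=C2) with the exocyclic enone C4'=C15' of dehydrozaluzanin C 7. Since 9 is made from 7, one guaianolide, dehydrocostus lactone 5, supplies both halves.
3. The cyclopentane of 5 (C1–C2–C3–C4–C5; it becomes ring A of the unprimed half and the spiro-cyclopentanone C1'–C2'–C3'–C4'–C5' of the primed half) is not closed as a five-membered ring. It is the six-membered ring A (C1–C2–C3–C4–C5–C10) of the eudesmanolide mesylate 4, contracted by a shift of C5 from C10 to C1; the same shift enlarges ring B to the cycloheptane and turns the C10 methyl into the exocyclic methylene.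
4. Feature that allows it: in each half the cis-fused ring-fusion carbon C1 of the cyclopentane is bonded to C10, which carries the exocyclic methylene C14. A trans-decalin with an equatorial 1β leaving group antiperiplanar to its C5–C10 bond delivers exactly this array, and that decalin (reynosin 3) comes from costunolide 1 by epoxidation and transannular cyclisation.
5. Order of ring formation: lactone and ten-membered ring (in 1) → decalin (step 2) → cyclopentane and cycloheptane (step 4) → cyclohexene with the spiro centre (step 9).

Key step: step 4

Remark: germacrane/eudesmane/guaiane locants (C1–C15) are used, primed for the half that carries the spiro-cyclopentanone; α/β have their usual sense in each half (H-1, H-5 and H-7 α, H-6 β); natural (+)-costunolide is the only chiral starting material.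

**Route**

Step 1
Reactants: 1 costunolide
Product: 2 1β,10α-epoxycostunolide ((1R,10R)-1,10-epoxygermacra-4E,11(13)-dien-12,6α-olide)
Conditions: mCPBA (1.05 equiv), CH2Cl2, 0 °C
Reagents that add atoms: meta-chloroperoxybenzoic acid, O=C(OO)c1cccc(Cl)c1
Why: Prilezhaev epoxidation should take the most electron-rich alkene, C1=C10 (C4=C5 is deactivated by the allylic lactone oxygen at C6, C11=C13 is conjugated to the carbonyl), and attack on the exposed outer face of the E-alkene in the crown conformer sets C1 and C10 as the trans 1β,10α-epoxide.

Step 2
Reactants: 2 1β,10α-epoxycostunolide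
Product: 3 reynosin (1β-hydroxy-5αH-eudesma-4(15),11(13)-dien-12,6α-olide; 10β-methyl)
Conditions: BF3·OEt2 (0.2 equiv), CH2Cl2, −78 to −30 °C
Reagents that add atoms: none
Why: Lewis-acid opening of the epoxide at tertiary C10 with transannular attack of C4=C5 (cation–olefin cyclisation through the chair–chair conformer) inverts C10, sets 5α-H of the trans-decalin from the E-alkene geometry and keeps the 1β oxygen, and loss of a C15 proton from the C4 cation should give the exocyclic alkene (the Δ3 isomer is the expected separable by-product).

Step 3
Reactants: 3 reynosin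
Product: 4 reynosin 1-O-methanesulfonate (1β-mesyloxy, equatorial)
Conditions: MsCl, Et3N, DMAP (cat.), CH2Cl2, 0 °C
Reagents that add atoms: methanesulfonyl chloride, CS(=O)(=O)Cl
Why: O-sulfonylation (via sulfene) of the only hydroxyl group takes place at oxygen, so the 1β configuration is retained and no other function reacts.

Step 4
Reactants: 4 reynosin 1-O-methanesulfonate
Product: 5 dehydrocostus lactone (1αH,5αH-guaia-4(15),10(14),11(13)-trien-12,6α-olide)
Conditions: KOAc (4 equiv), AcOH, 100 °C
Reagents that add atoms: none
Why: Heating in buffered acetic acid ionises the equatorial 1β-mesylate with participation of the antiperiplanar C5–C10 σ bond, so C5 migrates from C10 to C1 and the tertiary guaian-10-yl cation loses a proton from its methyl group (C14) to acetate. The closest known reaction type is the solvolytic Wagner–Meerwein rearrangement of decalin 1-sulfonates to hydroazulenes (eudesmane to guaiane). The cyclopentane C1–C2–C3–C4–C5 closes by this suprafacial 1,2-alkyl shift, a backside displacement of the mesylate by the migrating bond that contracts ring A from six to five atoms while ring B grows from six to seven. C1, the only new stereocentre, is set by inversion at the carbinol carbon (C5 enters on the α face), which gives the cis-fused 1α-H,5α-H hydroazulene, and the migrating C5 keeps its configuration. The step needs migration of C5–C10 in preference to C2–C3 and to simple elimination, secured because only the C5 shift leads to a tertiary cation and an equatorial leaving group has no antiperiplanar β-hydrogen; it also needs proton loss toward C14 and not toward C1 or C9, which rests on the three accessible methyl hydrogens and the weak acetate base and is the less secure point.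

Step 5
Reactants: 5 dehydrocostus lactone
Product: 6 3-epizaluzanin C (3α-hydroxy-1αH,5αH-guaia-4(15),10(14),11(13)-trien-12,6α-olide; 3R)
Conditions: SeO2 (0.5 equiv), t-BuOOH (2 equiv), CH2Cl2, 0 °C to rt
Reagents that add atoms: selenium dioxide, O=[Se]=O (oxygen carrier); tert-butyl hydroperoxide, CC(C)(C)OO (terminal oxygen source)
Why: Riley-type allylic oxidation (ene reaction, then [2,3]-sigmatropic shift) of the ring-A exocyclic alkene should functionalise its allylic methylene C3 in preference to the methine C5, and the reagent removes and replaces the hydrogen on the convex α face, which gives the 3α-alcohol (this configuration is erased in step 6).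

Step 6
Reactants: 6 3-epizaluzanin C
Product: 7 dehydrozaluzanin C (3-oxo-1αH,5αH-guaia-4(15),10(14),11(13)-trien-12,6α-olide)
Conditions: Dess–Martin periodinane (1.2 equiv), CH2Cl2, 0 °C to rt
Reagents that add atoms: none
Why: Dess–Martin oxidation converts the secondary allylic alcohol into the α-methylene cyclopentanone under neutral, non-nucleophilic conditions that leave the α-methylene lactone and the exocyclic alkenes alone; no stereocentre is formed.

Step 7
Reactants: 7 dehydrozaluzanin C
Product: 8 3-trimethylsilyloxy-1αH,5αH-guaia-2,4(15),10(14),11(13)-tetraen-12,6α-olide (silyl enol ether, C2=C3)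
Conditions: TMSOTf (1.3 equiv), Et3N (2 equiv), CH2Cl2, −78 to 0 °C
Reagents that add atoms: trimethylsilyl trifluoromethanesulfonate, C[Si](C)(C)OS(=O)(=O)C(F)(F)F
Why: Soft enolisation with O-silylation can only go toward C2, the single enolisable α-position of the C3 ketone (C4 is sp2), so the C2=C3 silyl enol ether forms without change at C1.

Step 8
Reactants: 8 silyl enol ether
Product: 9 3-oxo-5αH-guaia-1,4(15),10(14),11(13)-tetraen-12,6α-olide (dienone; diene C14=C10–C1=C2)
Conditions: Pd(OAc)2 (1.1 equiv), MeCN, rt
Reagents that add atoms: none
Why: Saegusa–Ito oxidation: the divalent palladium enolate at C2 undergoes β-hydride elimination of H-1 to give the C1=C2 enone in conjugation with C10=C14 and zerovalent palladium; the C1 stereocentre is removed and none is formed.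

Step 9
Reactants: 9 dienone; 7 dehydrozaluzanin C
Product: 10 spiro adduct (2-deoxy target; new bonds C14–C15' and C2–C4', C1=C10, H-2 α and cis to C5', C15' β and C2 α at C4' with respect to the primed half)
Conditions: toluene (1 M), BHT (cat.), 60 °C, dark; dienophile in threefold excess, surplus recovered by chromatography
Reagents that add atoms: none
Why: Intermolecular Diels–Alder reaction of the s-cis-locked diene with the exocyclic enone in the "ortho" sense (diene terminus C14 to the β-carbon C15', C2 to C4'), an addition in which every atom of both partners ends up in the adduct; C2 and C4' should be set by endo approach (C3' carbonyl over ring A of the diene) of the convex α face of 7 (syn to H-1' and H-5') onto the β face of 9, and the excess of 7 suppresses self-dimerisation of 9.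

Step 10
Reactants: 10 spiro adduct
Product: 12 target CNP0269880.2, via C2 hydroperoxide 11 (not isolated)
Conditions: O2 (1 atm), Cs2CO3 (0.2 equiv), P(OEt)3 (2 equiv), DMSO, rt
Reagents that add atoms: dioxygen, O=O
Why: Base-mediated α-hydroxylation of a ketone with O2 (dienolate autoxidation, phosphite reduction of the hydroperoxide in the flask): H-2 is the only acidic α-hydrogen that is also allylic, and in the non-chelated caesium dienolate the spiro C3' carbonyl should sit pseudoaxial on the β face away from the enolate oxygen, so oxygen enters at C2 from the α face and the hydroxyl ends up cis to C5'.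

**Compound list**

1 | costunolide ((3aS,6E,10E,11aR)-germacra-1(10),4,11(13)-trien-12,6α-olide) | C/C1=C\CC/C(C)=C/[C@H]2OC(=O)C(=C)[C@@H]2CC1 | starting material
2 | 1β,10α-epoxycostunolide ((1R,10R)-epoxide) | C[C@]12O[C@@H]1CC/C(C)=C/[C@H]3OC(=O)C(=C)[C@@H]3CC2 | intermediate
3 | reynosin (1β-hydroxy-5αH-eudesma-4(15),11(13)-dien-12,6α-olide) | C=C1CC[C@@H](O)[C@]2(C)CC[C@H]3C(=C)C(=O)O[C@@H]3[C@@H]12 | intermediate
4 | reynosin 1-O-methanesulfonate | C=C1CC[C@@H](OS(C)(=O)=O)[C@]2(C)CC[C@H]3C(=C)C(=O)O[C@@H]3[C@@H]12 | intermediate
5 | dehydrocostus lactone (1αH,5αH-guaia-4(15),10(14),11(13)-trien-12,6α-olide) | C=C1CC[C@H]2C(=C)CC[C@H]3C(=C)C(=O)O[C@@H]3[C@@H]12 | intermediate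
6 | 3-epizaluzanin C (3α-hydroxy derivative of 5) | C=C1[C@H](O)C[C@H]2C(=C)CC[C@H]3C(=C)C(=O)O[C@@H]3[C@@H]12 | intermediate
7 | dehydrozaluzanin C (3-oxo derivative of 5) | C=C1C(=O)C[C@H]2C(=C)CC[C@H]3C(=C)C(=O)O[C@@H]3[C@@H]12 | intermediate
8 | C2=C3 trimethylsilyl enol ether of 7 | C=C1C(O[Si](C)(C)C)=C[C@H]2C(=C)CC[C@H]3C(=C)C(=O)O[C@@H]3[C@@H]12 | intermediate
9 | dienone (1,2-dehydro-dehydrozaluzanin C) | C=C1C(=O)C=C2C(=C)CC[C@H]3C(=C)C(=O)O[C@@H]3[C@@H]12 | intermediate
10 | spiro Diels–Alder adduct (2-deoxy target, 2α-H) | C=C1C(=O)[C@@H]2C3=C(CC[C@H]4C(=C)C(=O)O[C@@H]4[C@@H]13)CC[C@]21C(=O)C[C@H]2C(=C)CC[C@H]3C(=C)C(=O)O[C@@H]3[C@H]21 | intermediate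
11 | C2 hydroperoxide of 10 (2α-OOH) | C=C1C(=O)[C@]2(OO)C3=C(CC[C@H]4C(=C)C(=O)O[C@@H]4[C@@H]13)CC[C@]21C(=O)C[C@H]2C(=C)CC[C@H]3C(=C)C(=O)O[C@@H]3[C@H]21 | intermediate
12 | target CNP0269880.2 (2α-hydroxy spiro dimer) | C=C1C(=O)[C@]2(O)C3=C(CC[C@H]4C(=C)C(=O)O[C@@H]4[C@@H]13)CC[C@]21C(=O)C[C@H]2C(=C)CC[C@H]3C(=C)C(=O)O[C@@H]3[C@H]21 | target

**Step count**

Total: 10 steps. Longest linear sequence: 10 steps (1 → 12); compound 7 enters step 9 a second time as the dienophile.

**Steps most likely to fail**

Step 4 (key step). What may go wrong: non-selective proton loss from the C10 cation (toward C1 or C9 instead of C14) or capture of the cation by acetate. The fallback sets out from 4 and comes back at 5. The rearrangement is run in buffered aqueous acetone (NaHCO3, acetone–water, 60 °C), so that water captures the cation on the convex face and gives 10α-hydroxy-1αH,5αH-guaia-4(15),11(13)-dien-12,6α-olide F1. F1 is then dehydrated with SOCl2/pyridine at −20 °C. This is an antiperiplanar elimination of the chlorosulfite in which H-1, cis to the leaving group, cannot take part; only methyl or C9 hydrogens can be removed, and the unhindered methyl should prevail, which gives 5. The ring contraction itself is unchanged; alkene formation is separated from it and placed under stereoelectronic control.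

Step 9. What may go wrong: self-dimerisation of dienone 9 through its own exocyclic enone, and insufficient discrimination between the two faces of the diene. The fallback sets out from 8 and comes back at 12. Rubottom oxidation of 8 with dimethyldioxirane (acetone/CH2Cl2, −78 °C) gives 2α-trimethylsilyloxy-dehydrozaluzanin C F2, which loses the silyl group on acidic work-up to give 2α-hydroxy-dehydrozaluzanin C F3. Dess–Martin oxidation of F3 gives the 2,3-diketone, which exists as its enol, the 2-hydroxy-dienone (diosphenol) F4. F4 and 7 with catalytic Et3N (toluene, rt) undergo a base-catalysed hydroxy-diene Diels–Alder reaction (vinylogous Michael addition of C14 to C15', then aldol closure of C4' onto C2). The oxido-diene is far more electron-rich than 9 and pairs with the enone of 7, and the C2 hydroxyl is placed by the same endo approach, so 12 forms directly and steps 8 to 10 are not needed.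

Step 10. What may go wrong: entry of oxygen on the β face of the dienolate, or oxygenation at the γ-position C10. The fallback sets out from 10 and comes back at 12. Compound 10 is deprotonated at C2 with KN(SiMe3)2 (THF, −78 °C) to the potassium dienolate F5. F5 is hydroxylated at −78 °C with an enantiopure (camphorsulfonyl)oxaziridine, the antipode being chosen for matched delivery to the α face, and quenched with NH4Cl. This replaces substrate-controlled autoxidation by a closed-shell electrophilic oxygen transfer under reagent control, which also favours the α-carbon.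

**Further compounds**

F1 | step 4 | 10α-hydroxy-1αH,5αH-guaia-4(15),11(13)-dien-12,6α-olide | C=C1CC[C@H]2[C@](C)(O)CC[C@H]3C(=C)C(=O)O[C@@H]3[C@@H]12
F2 | step 9 | 2α-trimethylsilyloxy-dehydrozaluzanin C | C=C1C(=O)[C@H](O[Si](C)(C)C)[C@H]2C(=C)CC[C@H]3C(=C)C(=O)O[C@@H]3[C@@H]12
F3 | step 9 | 2α-hydroxy-dehydrozaluzanin C | C=C1C(=O)[C@H](O)[C@H]2C(=C)CC[C@H]3C(=C)C(=O)O[C@@H]3[C@@H]12
F4 | step 9 | 2-hydroxy-3-oxo-5αH-guaia-1,4(15),10(14),11(13)-tetraen-12,6α-olide (diosphenol) | C=C1C(=O)C(O)=C2C(=C)CC[C@H]3C(=C)C(=O)O[C@@H]3[C@@H]12
F5 | step 10 | potassium C3 dienolate of 10 | C=C1C([O-])=C2C3=C(CC[C@H]4C(=C)C(=O)O[C@@H]4[C@@H]13)CC[C@]21C(=O)C[C@H]2C(=C)CC[C@H]3C(=C)C(=O)O[C@@H]3[C@H]21.[K+]
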